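**Strategy.** The methylenecyclohexane ring is disconnected at the bond between its methyl-bearing quaternary fusion carbon and the neighbouring CH that carries the two-carbon linker. This bond is formed last, in a bis-epoxide cascade on a substrate that already contains the complete right-hand perhydrobenzoxepine: a silyl triflate makes the inner epoxide oxygen open the terminal epoxide (left oxepane, as an epoxonium ion), and a regiodefined silyl enol ether then opens the epoxonium ion with inversion, closing the carbocycle as a cyclohexanone. The step exploits the anti relationship between the oxepane oxygen on the fusion CH and the new C–C bond, and the oxepane's ring-O/C3–OH pattern. The precursor is an acyclic (S,S,S)-diepoxy enol silane; Wittig methylenation finishes.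

Key step: step 8

Assumption: (5E)-geranylacetone is taken as purchasable as the pure E isomer and the L-fructose-derived enantiomer of the Shi ketone as available; the silyl ethers formed in the two cascades are cleaved in the acidic work-up of the same step.

**Step 1**
Reactants: 1 (5E)-geranylacetone
Product: 2 (S,S,S)-diepoxy ketone
Conditions: L-fructose-derived Shi ketone (0.3 equiv), Oxone (KHSO5), K2CO3, Bu4NHSO4, Na2B4O7/Na2EDTA buffer (pH 10.5), MeCN–CH2(OMe)2–H2O, 0 °C
Reagents that add atoms: potassium peroxymonosulfate [K+].[O-]S(=O)(=O)OO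
Why: Shi asymmetric epoxidation, in which the chiral dioxirane should epoxidise both electron-rich trisubstituted alkenes through the spiro transition state and set the three epoxide stereocentres (2S,3S and 2S) by catalyst control, while the ketone is not enolised at this pH.

**Step 2**
Reactants: 2 (S,S,S)-diepoxy ketone
Product: 5 diepoxy vinyl ketone, via Mannich base 3 (not isolated), via trimethylammonium iodide 4 (not isolated)
Conditions: LiN(i-Pr)2, THF, −78 °C; Me2N=CH2 I, −78 to 0 °C; MeI, Et2O, rt; aq NaHCO3, CH2Cl2, rt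
Reagents that add atoms: N,N-dimethylmethyleneiminium iodide C=[N+](C)C.[I-]
Why: Mannich reaction of the kinetic methyl-side lithium enolate, then exhaustive N-methylation and E1cB loss of trimethylamine, should unveil the vinyl ketone without touching the epoxides; no stereocentre is formed.

**Step 3**
Reactants: 5 diepoxy vinyl ketone
Product: 6 (Z)-trimethylsilyl enol ether bearing an allyl terminus
Conditions: CH2=CHMgBr, CuBr·SMe2 (10 mol%), Me3SiCl, HMPA, THF, −78 °C; Et3N, pentane work-up, used crude
Reagents that add atoms: vinylmagnesium bromide C=C[Mg]Br; chlorotrimethylsilane C[Si](C)(C)Cl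
Why: Copper-catalysed conjugate addition of the Grignard reagent with silyl chloride trapping should give the enol silane regiospecifically on the side of the former vinyl group, mainly as the Z isomer from the s-cis enone (the geometry is helpful but not essential); the trisubstituted epoxides are inert at −78 °C.

**Step 4**
Reactants: 6 (Z)-trimethylsilyl enol ether
Product: 8 trans-fused allyl hydroxy ketone (right-hand bicycle), via silyl ether 7 (not isolated)
Conditions: Me3SiOTf, 2,6-di-tert-butyl-4-methylpyridine, CH2Cl2, −78 °C; then 1 M aq HCl, THF, 0 °C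
Reagents that add atoms: none
Why: Silyl-triflate-promoted tandem oxa-/carbacyclisation (an epoxide-initiated cation–olefin cyclisation terminated by an enol silane), in which the inner epoxide oxygen opens the activated terminal epoxide at its tertiary carbon and the enol silane opens the epoxonium ion with inversion through a chair, so that the trans ring fusion follows from the (S,S)-epoxide, the carbinol centre is retained, and the allyl group sits equatorial (also the thermodynamic position next to the ketone).

**Step 5**
Reactants: 8 trans-fused allyl hydroxy ketone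
Product: 10 allyl diacetate, via magnesium dialkoxide 9 (not isolated)
Conditions: MeMgBr (excess), THF, −78 to 0 °C; then Ac2O, DMAP, 0 to 40 °C
Reagents that add atoms: methylmagnesium bromide C[Mg]Br; acetic anhydride CC(=O)OC(C)=O
Why: Grignard addition should occur from the equatorial direction because the axial face is blocked by the 1,3-diaxial angular methyl, giving the axial tertiary alkoxide with equatorial methyl (7R); both magnesium alkoxides are then acetylated in the same flask, which avoids acylating a hindered neutral tertiary alcohol.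

**Step 6**
Reactants: 10 allyl diacetate; 5 diepoxy vinyl ketone (excess, from step 2)
Product: 11 (E)-enone carrying both halves
Conditions: second-generation Hoveyda–Grubbs catalyst (5 mol%), CH2Cl2, 40 °C
Reagents that add atoms: none
Why: Olefin cross-metathesis between a terminal alkene and an electron-poor vinyl ketone should be selective for the cross product with E geometry; epoxides and acetates are tolerated and neither partner contains another alkene.

**Step 7**
Reactants: 11 (E)-enone
Product: 12 (Z)-triethylsilyl enol ether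
Conditions: Et3SiH, RhCl(PPh3)3 (2 mol%), toluene, 50 °C
Reagents that add atoms: triethylsilane CC[SiH](CC)CC
Why: Rhodium-catalysed 1,4-hydrosilylation of the enone with a monohydrosilane should deliver the silyl enol ether regiospecifically between the carbonyl carbon and the former α-carbon, a regiochemistry that enolisation of the saturated ketone could not secure.

**Step 8**
Reactants: 12 (Z)-triethylsilyl enol ether
Product: 14 tetracyclic keto alcohol, via silyl ether 13 (not isolated)
Conditions: Et3SiOTf, 2,6-di-tert-butyl-4-methylpyridine, CH2Cl2, −78 °C; then 1 M aq HCl, THF, rt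
Reagents that add atoms: none
Why: Et3SiOTf silylates the less hindered terminal epoxide, the inner epoxide oxygen attacks its tertiary carbon (7-endo, closing the left oxepane as a bicyclic epoxonium ion), and the enol silane carbon then opens the epoxonium ion at the methyl-bearing tertiary carbon with inversion (6-endo with respect to the enol double bond, chair, closing the cyclohexanone), after which the oxocarbenium ion releases its silyl group and regenerates the promoter. The closest known reaction type is the silyl-triflate-promoted tandem oxa-/carbacyclisation of 1,5-diepoxides terminated by enol silanes, the epoxide-initiated counterpart of a cation–olefin polycyclisation. The oxepane is therefore closed first and the carbocycle last, on a substrate that already carries both right-hand rings. The ether-bearing CH and the carbinol CH keep the configuration of the epoxides, the quaternary carbon is set by the invertive anti opening, and the linker-bearing α-carbon is set by the chair of the Z enol silane (side chain equatorial) and is in any case epimerisable to this more stable isomer. The step needs endo-selective opening at both tertiary epoxide carbons (secured by trisubstitution), C- rather than O-alkylation by the enol silane (secured by the six-membered chair), and survival of the acetates (hindered non-nucleophilic base, −78 °C).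

**Step 9**
Reactants: 14 tetracyclic keto alcohol
Product: 15 target compound
Conditions: Ph3PCH3Br, KN(SiMe3)2, THF, 0 °C to rt
Reagents that add atoms: methyltriphenylphosphonium bromide C[P+](c1ccccc1)(c1ccccc1)c1ccccc1.[Br-]
Why: Wittig methylenation, in which the non-stabilised ylide should react with the ketone faster than with the two hindered acetates, the free hydroxyl is only deprotonated, and the α-centre stays in its equatorial configuration; no new stereocentre is formed.

**Compound list**

1 | (5E)-6,10-dimethylundeca-5,9-dien-2-one ((E)-geranylacetone) | CC(=O)CC/C=C(\C)CCC=C(C)C | starting material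
2 | 4-[(2S,3S)-3-{2-[(2S)-3,3-dimethyloxiran-2-yl]ethyl}-3-methyloxiran-2-yl]butan-2-one | CC(=O)CC[C@@H]1O[C@@]1(C)CC[C@@H]2OC2(C)C | intermediate
3 | 1-(dimethylamino)-5-[(2S,3S)-3-{2-[(2S)-3,3-dimethyloxiran-2-yl]ethyl}-3-methyloxiran-2-yl]pentan-3-one (Mannich base) | CN(C)CCC(=O)CC[C@@H]1O[C@@]1(C)CC[C@@H]2OC2(C)C | intermediate
4 | {5-[(2S,3S)-3-{2-[(2S)-3,3-dimethyloxiran-2-yl]ethyl}-3-methyloxiran-2-yl]-3-oxopentyl}trimethylammonium iodide | C[N+](C)(C)CCC(=O)CC[C@@H]1O[C@@]1(C)CC[C@@H]2OC2(C)C.[I-] | intermediate
5 | 5-[(2S,3S)-3-{2-[(2S)-3,3-dimethyloxiran-2-yl]ethyl}-3-methyloxiran-2-yl]pent-1-en-3-one | C=CC(=O)CC[C@@H]1O[C@@]1(C)CC[C@@H]2OC2(C)C | intermediate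
6 | trimethyl{[(3Z)-1-[(2S,3S)-3-{2-[(2S)-3,3-dimethyloxiran-2-yl]ethyl}-3-methyloxiran-2-yl]hepta-3,6-dien-3-yl]oxy}silane | C=CC/C=C(\O[Si](C)(C)C)CC[C@@H]1O[C@@]1(C)CC[C@@H]2OC2(C)C | intermediate
7 | (3S,5aS,6S,9aS)-2,2,5a-trimethyl-6-(prop-2-en-1-yl)-3-[(trimethylsilyl)oxy]octahydro-1-benzoxepin-7(2H)-one | C=CC[C@H]1[C@]2(C)CC[C@H](O[Si](C)(C)C)C(C)(C)O[C@H]2CCC1=O | intermediate
8 | (3S,5aS,6S,9aS)-3-hydroxy-2,2,5a-trimethyl-6-(prop-2-en-1-yl)octahydro-1-benzoxepin-7(2H)-one (trans ring fusion, allyl equatorial) | C=CC[C@H]1[C@]2(C)CC[C@H](O)C(C)(C)O[C@H]2CCC1=O | intermediate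
9 | bis(bromomagnesium) dialkoxide of (3S,5aS,6S,7R,9aS)-2,2,5a,7-tetramethyl-6-(prop-2-en-1-yl)decahydro-1-benzoxepine-3,7-diol | C=CC[C@H]1[C@]2(C)CC[C@H]([O-])C(C)(C)O[C@H]2CC[C@@]1(C)[O-].[Mg+2].[Mg+2].[Br-].[Br-] | intermediate
10 | (3S,5aS,6S,7R,9aS)-2,2,5a,7-tetramethyl-6-(prop-2-en-1-yl)decahydro-1-benzoxepine-3,7-diyl diacetate (7-acetoxy axial, 7-methyl equatorial) | C=CC[C@H]1[C@]2(C)CC[C@H](OC(C)=O)C(C)(C)O[C@H]2CC[C@@]1(C)OC(C)=O | intermediate
11 | (3S,5aS,6S,7R,9aS)-6-[(2E)-6-{(2S,3S)-3-{2-[(2S)-3,3-dimethyloxiran-2-yl]ethyl}-3-methyloxiran-2-yl}-4-oxohex-2-en-1-yl]-2,2,5a,7-tetramethyldecahydro-1-benzoxepine-3,7-diyl diacetate | C(/C=C/C(=O)CC[C@@H]3O[C@@]3(C)CC[C@@H]4OC4(C)C)[C@H]1[C@]2(C)CC[C@H](OC(C)=O)C(C)(C)O[C@H]2CC[C@@]1(C)OC(C)=O | intermediate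
12 | (3S,5aS,6S,7R,9aS)-6-[(3Z)-6-{(2S,3S)-3-{2-[(2S)-3,3-dimethyloxiran-2-yl]ethyl}-3-methyloxiran-2-yl}-4-[(triethylsilyl)oxy]hex-3-en-1-yl]-2,2,5a,7-tetramethyldecahydro-1-benzoxepine-3,7-diyl diacetate | C(C/C=C(\O[Si](CC)(CC)CC)CC[C@@H]3O[C@@]3(C)CC[C@@H]4OC4(C)C)[C@H]1[C@]2(C)CC[C@H](OC(C)=O)C(C)(C)O[C@H]2CC[C@@]1(C)OC(C)=O | intermediate
13 | (3S,5aS,6S,7R,9aS)-6-{2-[(3S,5aS,6S,9aS)-2,2,5a-trimethyl-7-oxo-3-[(triethylsilyl)oxy]decahydro-1-benzoxepin-6-yl]ethyl}-2,2,5a,7-tetramethyldecahydro-1-benzoxepine-3,7-diyl diacetate | O=C1CC[C@@H]2OC(C)(C)[C@@H](O[Si](CC)(CC)CC)CC[C@@]2(C)[C@@H]1CC[C@H]1[C@]2(C)CC[C@H](OC(C)=O)C(C)(C)O[C@H]2CC[C@@]1(C)OC(C)=O | intermediate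
14 | (3S,5aS,6S,7R,9aS)-6-{2-[(3S,5aS,6S,9aS)-3-hydroxy-2,2,5a-trimethyl-7-oxodecahydro-1-benzoxepin-6-yl]ethyl}-2,2,5a,7-tetramethyldecahydro-1-benzoxepine-3,7-diyl diacetate | O=C1CC[C@@H]2OC(C)(C)[C@@H](O)CC[C@@]2(C)[C@@H]1CC[C@H]1[C@]2(C)CC[C@H](OC(C)=O)C(C)(C)O[C@H]2CC[C@@]1(C)OC(C)=O | intermediate
15 | (3S,5aS,6S,7R,9aS)-6-{2-[(3S,5aS,6R,9aS)-3-hydroxy-2,2,5a-trimethyl-7-methylidenedecahydro-1-benzoxepin-6-yl]ethyl}-2,2,5a,7-tetramethyldecahydro-1-benzoxepine-3,7-diyl diacetate (CNP0412606.1) | C=C1CC[C@@H]2OC(C)(C)[C@@H](O)CC[C@@]2(C)[C@@H]1CC[C@H]1[C@]2(C)CC[C@H](OC(C)=O)C(C)(C)O[C@H]2CC[C@@]1(C)OC(C)=O | target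

**Step count and risks**

Total step count: 9. Longest linear sequence: 9 steps (1 to 15; compound 5 is made once and enters twice, in steps 3 and 6).

Steps most likely to fail:

Step 8. The enol silane may be lost by protodesilylation before it intercepts the epoxonium ion, or it may alkylate on oxygen, so that the carbocycle is not closed. The fallback changes the terminating nucleophile to an allylsilane, which is not hydrolysable and already carries the methylene carbon. It sets out from 12: CsF and PhNTf2 in DME should give the (Z)-enol triflate F1. Kumada coupling (Me3SiCH2MgCl, Pd(PPh3)4, THF, 0 °C) should then give the (Z)-allylsilane F2 with retention of geometry. The same cascade (Me3SiOTf, 2,6-di-tert-butyl-4-methylpyridine, CH2Cl2, −78 °C) should close the oxepane and then the carbocycle, with loss of silicon forming the exocyclic methylene, to give the silyl ether of the target F3. Acidic work-up hydrolyses F3, and the fallback comes back to the route at 15, bypassing 14.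

Step 5. The hindered ketone may be enolised instead of attacked, and the axial tertiary magnesium alkoxide may be acylated incompletely. The fallback separates the two events and changes the acylation from alkoxide trapping to Lewis-acid catalysis. It sets out from 8: the organocerium reagent from MeLi and CeCl3 (THF, −78 °C) should add without enolisation and give, after aqueous work-up, the diol F4. F4 is then acetylated on both hydroxyls with Ac2O and catalytic Bi(OTf)3 in MeCN at rt, and the fallback comes back at 10.

Step 9. Acyl transfer from the acetates to the basic ylide, or slow addition to the hindered ketone, may erode the last step. The fallback is a two-stage Peterson olefination under weakly basic then acidic conditions. It sets out from 14: Me3SiCH2MgCl with CeCl3 (THF, −78 °C) should add to the ketone chemoselectively and give the β-hydroxysilane F5 (either carbinol epimer serves). HF·pyridine in THF then induces anti elimination of the silanol to the exocyclic alkene, and the fallback comes back at 15.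

**Further compounds**

F1 | step 8 | (3S,5aS,6S,7R,9aS)-6-[(3Z)-6-{(2S,3S)-3-{2-[(2S)-3,3-dimethyloxiran-2-yl]ethyl}-3-methyloxiran-2-yl}-4-{[(trifluoromethyl)sulfonyl]oxy}hex-3-en-1-yl]-2,2,5a,7-tetramethyldecahydro-1-benzoxepine-3,7-diyl diacetate | C(C/C=C(\OS(=O)(=O)C(F)(F)F)CC[C@@H]3O[C@@]3(C)CC[C@@H]4OC4(C)C)[C@H]1[C@]2(C)CC[C@H](OC(C)=O)C(C)(C)O[C@H]2CC[C@@]1(C)OC(C)=O
F2 | step 8 | (3S,5aS,6S,7R,9aS)-6-[(3Z)-6-{(2S,3S)-3-{2-[(2S)-3,3-dimethyloxiran-2-yl]ethyl}-3-methyloxiran-2-yl}-4-[(trimethylsilyl)methyl]hex-3-en-1-yl]-2,2,5a,7-tetramethyldecahydro-1-benzoxepine-3,7-diyl diacetate | C(C/C=C(\C[Si](C)(C)C)CC[C@@H]3O[C@@]3(C)CC[C@@H]4OC4(C)C)[C@H]1[C@]2(C)CC[C@H](OC(C)=O)C(C)(C)O[C@H]2CC[C@@]1(C)OC(C)=O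
F3 | step 8 | 3-O-trimethylsilyl ether of the target 15 (left-hand oxepane carbinol silylated) | C=C1CC[C@@H]2OC(C)(C)[C@@H](O[Si](C)(C)C)CC[C@@]2(C)[C@@H]1CC[C@H]1[C@]2(C)CC[C@H](OC(C)=O)C(C)(C)O[C@H]2CC[C@@]1(C)OC(C)=O
F4 | step 5 | (3S,5aS,6S,7R,9aS)-2,2,5a,7-tetramethyl-6-(prop-2-en-1-yl)decahydro-1-benzoxepine-3,7-diol | C=CC[C@H]1[C@]2(C)CC[C@H](O)C(C)(C)O[C@H]2CC[C@@]1(C)O
F5 | step 9 | β-hydroxysilane from 14: the left-hand ketone carbon carries OH and CH2SiMe3 (configuration at this carbon not defined) | C[Si](C)(C)CC1(O)CC[C@@H]2OC(C)(C)[C@@H](O)CC[C@@]2(C)[C@@H]1CC[C@H]1[C@]2(C)CC[C@H](OC(C)=O)C(C)(C)O[C@H]2CC[C@@]1(C)OC(C)=O
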